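(The earlier runs and the new flask were generated by integration for substances that don't exist; the scatter is artificial.)

G is the account to keep in these flasks: D, held, goes on delivering Q, so you book every mole against G, the limiting reagent, and it stands as G, GQ or X.

| flask | G | D | J | remark | time |
|---|---|---|---|---|---|
| north-west | 0.17 M | 14 mM (held) | 8.4 mM | run made earlier |  |
| winter | 0.17 M | 14 mM (held) | 4.2 mM |  | 20 h |
| autumn | 0.17 M | 14 mM (held) | 4.2 mM |  | 60 h |
- north-west (time / h: GQ / %, G / %): 0.333: 1.4, 98.3; 0.667: 2.4, 100.1; 1.50: 4.5, 95.2; 4.00: 12.8, 83.2

(each reading ± 1 percentage point)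
- at the start none of Q is dissolved
- what was read earlier has a scatter of 1 percentage point, one standard deviation
- what may be going on: G + Q <-> X; GQ + J <-> X + J; D <-> Q; G + Q <-> GQ
- no earlier run changes the charge of J; that part of a forecast is a guess
- which of the two there is more of at the end, winter (X / GQ)
- which of the two there is more of at the end, autumn (X / GQ)
- final GQ, as a percentage of the G charged, in winter
- final GQ, as a percentage of the G charged, in autumn

Take the last line of the north-west run as a ledger: with G at 83.2% and GQ at 12.8%, X closes the books at 4.00%, a difference of two readings that each scatter by 1 percentage point, so what follows is loose. My own reckoning uses two time constants. The feed treats the loss of G as pseudo-first-order. The drain time τ is the time constant with which I let GQ leak into X, booking all X as coming that way; if GQ rises about linearly from zero, c_X/c_GQ = t/(2τ). I guess that τ varies inversely with c_J, since no earlier run tests this.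

τ_G = 21.7 h

τ, north-west = 6.40 h

τ, winter = 12.8 h

This drain time closes the winter ledger at 20 h:

G left = 39.9%

c_X/c_GQ = 0.781

GQ = 33.8%, X = 26.3%

I do not stretch a linear rise to 60 h, so I give no autumn figure.

The forecast says GQ with 29% for winter and X with 13% for autumn, and it warns of its drain constant that “that figure is poorly fixed”. My winter GQ stands higher than its figure.

Winter gives 40.8% GQ against 23.8% X, and autumn 17.4% GQ against 76.7% X.

    G + Q ⇌ X (K = 22000 /M, k = 0.00320 /M/min)
    GQ + J ⇌ X + J, rate k2*[J]*[GQ] forward; the back reaction follows from the equilibrium constant (k = 0.170 /M/min)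
    D ⇌ Q, rate k3*(csat - [Q]) (kL = 0.0110 /min)
    G + Q ⇌ GQ (K = 250 /M, k = 0.280 /M/min)

At 8.43 h winter made GQ 3.05 times as fast as it used it up, each step taken net, so GQ was made faster than it went. Read from winter's final ledger, the same rule gives τ = 17.2 h, longer than the 12.8 h I carried in.

In the neighbour flask, winter with J at 0.0017 M, that τ scales to 42.5 h, which gives c_X/c_GQ = 0.236 at 20 h. The computed flask holds 51.2% GQ and 11.8% X, a ratio of 0.230.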